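**Retrosynthetic overview**
1. Target acrylic acid ⇐ enol triflate (palladium hydroxycarbonylation) ⇐ C2 methyl ketone ⇐ C2 ethyl ester of the 3,6-dihydro-2H-pyran; the ester carbon becomes the acrylate α-carbon.
2. Dihydropyran (the only ring of the skeleton, closed last) ⇐ [2,3]-sigmatropic ring expansion of an oxonium ylide made from a racemic 2-homofarnesyl-2-vinyloxirane and ethyl diazoacetate under a chiral monovalent copper catalyst. O1–C2 and C2–C3 form, the olefin moves to C4=C5, C2 is set, and the oxirane, a ring absent from the target, is consumed.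
3. Enabling feature: in the ring, O1–C2–C3–C4=C5 is a homoallyl ether (the retron of an allyl oxonium ylide [2,3]-shift) and C6 ties O1 back to C5. O1, C5 and C6 can therefore start as a strained oxirane whose C5 carries the future C4=C3 vinyl group, and C2 carries a carbonyl-derived carbon, the acceptor group of the carbene.
4. Vinyl oxirane ⇐ Corey–Chaykovsky reaction of a vinyl ketone ⇐ Weinreb amide ⇐ (2E,6E)-farnesyl bromide + enolate of N-methoxy-N-methylacetamide (both E-olefins are bought in).
5. Ring order: temporary oxirane (step 3), then dihydropyran (step 4); no protecting groups.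

Key step: step 4

Assumption: the sense of induction of the copper–bis(oxazoline) carbene transfer can be assigned by a model reaction; of the two equally available ligand enantiomers, the one that gives the (2S) ring-expansion product is used.

**Step 1**
Reactants: 1 (2E,6E)-farnesyl bromide [(2E,6E)-1-bromo-3,7,11-trimethyldodeca-2,6,10-triene]; 2 N-methoxy-N-methylacetamide
Product: 4 (4E,8E)-N-methoxy-N,5,9,13-tetramethyltetradeca-4,8,12-trienamide, via lithium amide enolate 3 (not isolated)
Conditions: 2 (1.3 equiv), LiN(iPr)2 (1.3 equiv), THF, −78 °C, 30 min; then 1, −78 → −30 °C; aq. NH4Cl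
Reagents that add atoms: lithium diisopropylamide, CC(C)N([Li])C(C)C (lithium, kept in 3 only)
Why: Enolate alkylation (SN2) of the amide lithium enolate at the unhindered primary allylic CH2Br should join the two fragments without touching the E-olefins; no stereocentre is formed.

**Step 2**
Reactants: 4 (4E,8E)-N-methoxy-N,5,9,13-tetramethyltetradeca-4,8,12-trienamide
Product: 6 (6E,10E)-7,11,15-trimethylhexadeca-1,6,10,14-tetraen-3-one, via bromomagnesium hemiaminal adduct 5 (not isolated)
Conditions: CH2=CHMgBr (1.5 equiv), THF, −20 → 0 °C; inverse quench into cold 1 M aq. HCl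
Reagents that add atoms: vinylmagnesium bromide, C=C[Mg]Br
Why: Weinreb ketone synthesis: the chelated adduct 5 survives until the quench, so only one vinyl group should be delivered, and the cold acidic quench protonates the released amine before it can add to the enone.

**Step 3**
Reactants: 6 (6E,10E)-7,11,15-trimethylhexadeca-1,6,10,14-tetraen-3-one
Product: 7 rac-2-ethenyl-2-[(3E,7E)-4,8,12-trimethyltrideca-3,7,11-trien-1-yl]oxirane
Conditions: Me3SI (1.5 equiv), n-BuLi (1.4 equiv), THF, −10 °C; then 6, −10 °C → rt
Reagents that add atoms: trimethylsulfonium iodide, C[S+](C)C.[I-]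
Why: Corey–Chaykovsky epoxidation: the unstabilised sulfonium ylide should add 1,2 to the enone carbonyl and the betaine closes to the vinyl oxirane; the quaternary centre is made racemic on purpose because it becomes sp2 in step 4.

**Step 4**
Reactants: 7 rac-2-ethenyl-2-[(3E,7E)-4,8,12-trimethyltrideca-3,7,11-trien-1-yl]oxirane; 8 ethyl diazoacetate
Product: 10 ethyl (2S)-5-[(3E,7E)-4,8,12-trimethyltrideca-3,7,11-trien-1-yl]-3,6-dihydro-2H-pyran-2-carboxylate, via oxonium ylide 9 (not isolated)
Conditions: Cu(MeCN)4PF6 (5 mol %), enantiopure 2,2'-isopropylidenebis(4-tert-butyl-2-oxazoline) (6 mol %, whichever series gives (2S)-10), CH2Cl2, rt; 8 (1.5 equiv) added by syringe pump over 10 h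
Reagents that add atoms: none
Why: Proposed new method: the chiral monovalent copper carbene formed from 8 should be attacked by the oxirane oxygen of 7 through the lone pair syn to the vinyl group to give oxonium ylide 9, which stays associated with copper; its carbanionic carbon then bonds to the vinyl terminus while the allylic, strained C–O bond of the oxirane breaks, a [2,3]-sigmatropic shift through a five-centre envelope transition state driven by release of the oxirane strain. The closest known reaction types are the racemic ring expansion of vinyl oxiranes with diazoacetates under Cu(hfacac)2 catalysis (same bond reorganisation), and the enantioselective ring expansion of oxetanes and [2,3]-rearrangement of allyl ether oxonium ylides with diazoacetates under chiral monovalent copper or chiral dirhodium tetracarboxamidate catalysts (same source of asymmetry); new is their combination on a 2,2-disubstituted vinyl oxirane. The dihydropyran is closed by a three-atom ring enlargement of the oxirane (3 → 6), with O1–C2 from ylide formation and C2–C3 from the sigmatropic shift, and the C4=C5 olefin must be cis because both C3 and C6 are held in the new ring. The only new stereocentre, C2, is controlled by the bis(oxazoline) ligand, which shields one face of the carbene carbon and remains on the ylide until C2–C3 forms; the quaternary centre of 7 becomes sp2 C5, so both enantiomers of 7 can converge on one product. The step needs O-ylide formation to win over cyclopropanation of the four olefins, and the [2,3]-shift to win over a [1,2]-shift or deoxygenation. The electrophilic cationic copper carbene should prefer the unhindered oxygen lone pair to the trisubstituted side-chain olefins (shielded from the tert-butyl-flanked carbene) and to the vinyl group (deactivated by the adjacent C–O bond), and the vinyl group directly on the oxirane carbon offers the concerted, strain-releasing [2,3] path.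

**Step 5**
Reactants: 10 ethyl (2S)-5-[(3E,7E)-4,8,12-trimethyltrideca-3,7,11-trien-1-yl]-3,6-dihydro-2H-pyran-2-carboxylate
Product: 13 1-[(2S)-5-[(3E,7E)-4,8,12-trimethyltrideca-3,7,11-trien-1-yl]-3,6-dihydro-2H-pyran-2-yl]ethan-1-one, via Weinreb amide 11 (not isolated), via bromomagnesium hemiaminal adduct 12 (not isolated)
Conditions: MeNH(OMe)·HCl (1.5 equiv), iPrMgCl (3.0 equiv), THF, −20 °C, 1 h; then MeMgBr (2.0 equiv), −20 → 0 °C; aq. NH4Cl
Reagents that add atoms: methylmagnesium bromide, C[Mg]Br; N,O-dimethylhydroxylamine hydrochloride, CNOC.Cl (kept in 11 and 12 only)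
Why: One-pot Weinreb amidation of the ester by the magnesium amide followed by Grignard addition (Weinreb ketone synthesis) should stop at the ketone because adduct 12 collapses only on work-up, and the cold, non-enolising conditions keep C2 configured.

**Step 6**
Reactants: 13 1-[(2S)-5-[(3E,7E)-4,8,12-trimethyltrideca-3,7,11-trien-1-yl]-3,6-dihydro-2H-pyran-2-yl]ethan-1-one
Product: 15 1-[(2S)-5-[(3E,7E)-4,8,12-trimethyltrideca-3,7,11-trien-1-yl]-3,6-dihydro-2H-pyran-2-yl]ethenyl trifluoromethanesulfonate, via potassium enolate 14 (not isolated)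
Conditions: KN(SiMe3)2 (1.1 equiv), THF, −78 °C (13 added to the base), 30 min; then Comins' reagent (1.2 equiv), −78 → −40 °C; aq. NH4Cl
Reagents that add atoms: Comins' reagent [N-(5-chloropyridin-2-yl)bis(trifluoromethanesulfonimide)], FC(F)(F)S(=O)(=O)N(c1ccc(Cl)cn1)S(=O)(=O)C(F)(F)F; potassium bis(trimethylsilyl)amide, C[Si](C)(C)N([K])[Si](C)(C)C (potassium, kept in 14 only)
Why: Kinetic enolate formation at the unhindered methyl group with a bulky amide base at −78 °C, then O-triflation of the enolate (enol triflate synthesis), should leave the slower-to-deprotonate tertiary α-alkoxy C2–H and hence the C2 configuration untouched.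

**Step 7**
Reactants: 15 1-[(2S)-5-[(3E,7E)-4,8,12-trimethyltrideca-3,7,11-trien-1-yl]-3,6-dihydro-2H-pyran-2-yl]ethenyl trifluoromethanesulfonate
Product: 16 2-[(2S)-5-[(3E,7E)-4,8,12-trimethyltrideca-3,7,11-trien-1-yl]-3,6-dihydro-2H-pyran-2-yl]prop-2-enoic acid (target)
Conditions: Pd(OAc)2 (5 mol %), PPh3 (10 mol %), KOAc (4 equiv), CO (1 atm), DMF–H2O (10:1), rt → 40 °C; then aq. citric acid to pH 4
Reagents that add atoms: carbon monoxide, [C-]#[O+]; water, O
Why: Palladium-catalysed hydroxycarbonylation of a vinyl triflate (oxidative addition to zerovalent palladium, CO insertion, hydrolysis of the acyl–palladium) should install the carboxyl carbon on the 1,1-disubstituted olefin under near-neutral conditions that leave the polyene, the ring olefin and C2 untouched.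

**Compound list**
1 | (2E,6E)-farnesyl bromide | BrC/C=C(\C)CC/C=C(\C)CCC=C(C)C | starting material
2 | N-methoxy-N-methylacetamide | CC(=O)N(C)OC | starting material
3 | lithium 1-[methoxy(methyl)amino]ethen-1-olate (lithium enolate of 2) | C=C(O[Li])N(C)OC | intermediate (not isolated)
4 | (4E,8E)-N-methoxy-N,5,9,13-tetramethyltetradeca-4,8,12-trienamide | CON(C)C(=O)CC/C=C(\C)CC/C=C(\C)CCC=C(C)C | intermediate
5 | bromomagnesium (6E,10E)-3-[methoxy(methyl)amino]-7,11,15-trimethylhexadeca-1,6,10,14-tetraen-3-olate | C=CC(O[Mg]Br)(CC/C=C(\C)CC/C=C(\C)CCC=C(C)C)N(C)OC | intermediate (not isolated)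
6 | (6E,10E)-7,11,15-trimethylhexadeca-1,6,10,14-tetraen-3-one | C=CC(=O)CC/C=C(\C)CC/C=C(\C)CCC=C(C)C | intermediate
7 | rac-2-ethenyl-2-[(3E,7E)-4,8,12-trimethyltrideca-3,7,11-trien-1-yl]oxirane | C=CC1(CC/C=C(\C)CC/C=C(\C)CCC=C(C)C)CO1 | intermediate
8 | ethyl diazoacetate | CCOC(=O)C=[N+]=[N-] | starting material
9 | oxonium ylide of 7 and the ethoxycarbonylcarbene (drawn without copper) | CCOC(=O)[CH-][O+]1CC1(C=C)CC/C=C(\C)CC/C=C(\C)CCC=C(C)C | intermediate (not isolated)
10 | ethyl (2S)-5-[(3E,7E)-4,8,12-trimethyltrideca-3,7,11-trien-1-yl]-3,6-dihydro-2H-pyran-2-carboxylate | CCOC(=O)[C@@H]1CC=C(CC/C=C(\C)CC/C=C(\C)CCC=C(C)C)CO1 | intermediate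
11 | (2S)-N-methoxy-N-methyl-5-[(3E,7E)-4,8,12-trimethyltrideca-3,7,11-trien-1-yl]-3,6-dihydro-2H-pyran-2-carboxamide | CON(C)C(=O)[C@@H]1CC=C(CC/C=C(\C)CC/C=C(\C)CCC=C(C)C)CO1 | intermediate (not isolated)
12 | bromomagnesium 1-[methoxy(methyl)amino]-1-[(2S)-5-[(3E,7E)-4,8,12-trimethyltrideca-3,7,11-trien-1-yl]-3,6-dihydro-2H-pyran-2-yl]ethan-1-olate | CC(O[Mg]Br)(N(C)OC)[C@@H]1CC=C(CC/C=C(\C)CC/C=C(\C)CCC=C(C)C)CO1 | intermediate (not isolated)
13 | 1-[(2S)-5-[(3E,7E)-4,8,12-trimethyltrideca-3,7,11-trien-1-yl]-3,6-dihydro-2H-pyran-2-yl]ethan-1-one | CC(=O)[C@@H]1CC=C(CC/C=C(\C)CC/C=C(\C)CCC=C(C)C)CO1 | intermediate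
14 | potassium 1-[(2S)-5-[(3E,7E)-4,8,12-trimethyltrideca-3,7,11-trien-1-yl]-3,6-dihydro-2H-pyran-2-yl]ethen-1-olate | C=C(O[K])[C@@H]1CC=C(CC/C=C(\C)CC/C=C(\C)CCC=C(C)C)CO1 | intermediate (not isolated)
15 | 1-[(2S)-5-[(3E,7E)-4,8,12-trimethyltrideca-3,7,11-trien-1-yl]-3,6-dihydro-2H-pyran-2-yl]ethenyl trifluoromethanesulfonate | C=C(OS(=O)(=O)C(F)(F)F)[C@@H]1CC=C(CC/C=C(\C)CC/C=C(\C)CCC=C(C)C)CO1 | intermediate
16 | 2-[(2S)-5-[(3E,7E)-4,8,12-trimethyltrideca-3,7,11-trien-1-yl]-3,6-dihydro-2H-pyran-2-yl]prop-2-enoic acid | C=C(C(=O)O)[C@@H]1CC=C(CC/C=C(\C)CC/C=C(\C)CCC=C(C)C)CO1 | target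

**Totals**
Total step count: 7. Longest linear sequence: 7 steps (from 1 or 2 to 16).

**Steps most likely to fail**

Step 4 (proposed new method). Three processes may go wrong. The copper carbene may add to the vinyl group or to the electron-rich side-chain olefins (cyclopropanation) faster than to the weakly basic oxirane oxygen. The ylide may form through the lone pair on the side away from the vinyl group and then decay by deoxygenation or a [1,2]-shift. One enantiomer of the racemic oxirane may pair poorly with the ligand, so that facial control at C2 is incomplete. The fallback uses only known chemistry, sets out from 1 and comes back to the route at 10. C-alkylation of the dianion of 2-methylprop-2-en-1-ol (n-BuLi, TMEDA, Et2O) with 1 should give the allylic alcohol (5E,9E)-6,10,14-trimethyl-2-methylidenepentadeca-5,9,13-trien-1-ol F1. Appel bromination (CBr4, PPh3, CH2Cl2, 0 °C) converts it into (5E,9E)-1-bromo-6,10,14-trimethyl-2-methylidenepentadeca-5,9,13-triene F2. O-Alkylation of the purchased chiral building block ethyl (2S)-2-hydroxypent-4-enoate F3 (also accessible from L-allylglycine by diazotisation with retention and esterification) with F2 under Ag2O in Et2O should give the diene ether ethyl (2S)-2-{[(5E,9E)-6,10,14-trimethyl-2-methylidenepentadeca-5,9,13-trien-1-yl]oxy}pent-4-enoate F4, whose stereocentre comes from the chiral pool. Ring-closing metathesis with the second-generation Grubbs catalyst RuCl2(=CHPh)(PCy3)(H2IMes) in CH2Cl2 at 40 °C then closes the same ring at C4=C5 and delivers 10.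

Step 6. Deprotonation on the C2 side, or equilibration of the kinetic enolate before O-sulfonylation, would give the regioisomeric enol triflate and erode the configuration at C2. The fallback avoids enolate chemistry, sets out from 10 and comes back at 16. Reduction of 10 with DIBAL-H (CH2Cl2, −78 °C) should give (2S)-5-[(3E,7E)-4,8,12-trimethyltrideca-3,7,11-trien-1-yl]-3,6-dihydro-2H-pyran-2-carbaldehyde F5. Ohira–Bestmann homologation (dimethyl (1-diazo-2-oxopropyl)phosphonate, K2CO3, MeOH, 0 °C) converts it into the terminal alkyne (2S)-2-ethynyl-5-[(3E,7E)-4,8,12-trimethyltrideca-3,7,11-trien-1-yl]-3,6-dihydro-2H-pyran F6. Markovnikov-selective palladium-catalysed hydrocarboxylation of F6 with formic acid (Pd(OAc)2, Xantphos, catalytic Ac2O, toluene, 80 °C) should then give 16 directly.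

Step 3. Conjugate addition of the ylide, or base-induced oligomerisation of the unhindered vinyl ketone, may compete with 1,2-addition. The fallback bypasses the enone, sets out from 4 and comes back at 7. Chloromethyllithium (ICH2Cl, MeLi·LiBr, THF–Et2O, −78 °C) should convert 4 into the chloromethyl ketone (5E,9E)-1-chloro-6,10,14-trimethylpentadeca-5,9,13-trien-2-one F7. Addition of CH2=CHMgBr at −78 °C gives the chlorohydrin rac-(6E,10E)-3-(chloromethyl)-7,11,15-trimethylhexadeca-1,6,10,14-tetraen-3-ol F8, which closes to 7 with aq. NaOH in Et2O.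

**Further compounds**
F1 | step 4 | (5E,9E)-6,10,14-trimethyl-2-methylidenepentadeca-5,9,13-trien-1-ol | C=C(CO)CC/C=C(\C)CC/C=C(\C)CCC=C(C)C
F2 | step 4 | (5E,9E)-1-bromo-6,10,14-trimethyl-2-methylidenepentadeca-5,9,13-triene | C=C(CBr)CC/C=C(\C)CC/C=C(\C)CCC=C(C)C
F3 | step 4 | ethyl (2S)-2-hydroxypent-4-enoate | CCOC(=O)[C@@H](O)CC=C
F4 | step 4 | ethyl (2S)-2-{[(5E,9E)-6,10,14-trimethyl-2-methylidenepentadeca-5,9,13-trien-1-yl]oxy}pent-4-enoate | CCOC(=O)[C@@H](OCC(=C)CC/C=C(\C)CC/C=C(\C)CCC=C(C)C)CC=C
F5 | step 6 | (2S)-5-[(3E,7E)-4,8,12-trimethyltrideca-3,7,11-trien-1-yl]-3,6-dihydro-2H-pyran-2-carbaldehyde | O=C[C@@H]1CC=C(CC/C=C(\C)CC/C=C(\C)CCC=C(C)C)CO1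
F6 | step 6 | (2S)-2-ethynyl-5-[(3E,7E)-4,8,12-trimethyltrideca-3,7,11-trien-1-yl]-3,6-dihydro-2H-pyran | C#C[C@@H]1CC=C(CC/C=C(\C)CC/C=C(\C)CCC=C(C)C)CO1
F7 | step 3 | (5E,9E)-1-chloro-6,10,14-trimethylpentadeca-5,9,13-trien-2-one | ClCC(=O)CC/C=C(\C)CC/C=C(\C)CCC=C(C)C
F8 | step 3 | rac-(6E,10E)-3-(chloromethyl)-7,11,15-trimethylhexadeca-1,6,10,14-tetraen-3-ol | C=CC(O)(CCl)CC/C=C(\C)CC/C=C(\C)CCC=C(C)C
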